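**Retrosynthetic overview**

1. Carotenoid locants are used: ring A = C1–C6 (acetylenic end, C3–OH), chain C7 to C15 then C15' to C7', ring B = C1'–C6' (dihydro end, C3'–OH), C20 = methyl on C13. The C40 skeleton is cut at the C14–C15 single bond and, in the same operation, at the C13–C20 bond.
2. Enabling feature: C14 is the unsubstituted CH end of the methyl-branched alkene C13(C20)=C14, the imprint of a syn methylalumination of a terminal alkyne C13≡C14–H, and C15 is the end of the (E)-disubstituted alkene C15=C15', which can carry bromide. A ring A C18 dienediyne, AlMe3 and a ring B C21 (E)-bromotetraene are therefore joined in one pot (Zr-catalysed carboalumination, then Pd/Zn alkenyl–alkenyl coupling), which installs C20, fixes C13=C14 as E and completes the skeleton.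
3. C18 dienediyne: ring A enol triflate plus (E)-3-methylpent-2-en-4-yn-1-ol (Sonogashira, C6–C7), oxidation, silylpropargyl phosphonate olefination (C11=C12), C-desilylation.
4. C21 bromide: the same enol triflate plus a homopropargyl zinc reagent (sp2–sp3 Negishi, C6'–C7'), then two rounds of methylalumination/coupling with (E)-1-bromo-2-iodoethene (C10'–C11' and C14'–C15') separated by an ethynylation (C12'–C13').
5. Ring order: no ring is formed. Rings A and B are both taken intact from (4R,6R)-actinol, which supplies C3 and C3' as R; one enol triflate provides the C5=C6 and C5'=C6' double bonds; the last step removes both silyl ethers.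

Key step: step 13

Assumption: (4R,6R)-actinol and geometrically pure (E)-3-methylpent-2-en-4-yn-1-ol are taken as purchasable; all polyene intermediates are handled with exclusion of light and air.

**Route**

Step 1
Reactants: 1 (4R,6R)-4-hydroxy-2,2,6-trimethylcyclohexan-1-one
Product: 2 (4R,6R)-4-(tert-butyldimethylsilyloxy)-2,2,6-trimethylcyclohexan-1-one
Conditions: TBSCl, imidazole, DMF, 23 °C
Reagents that add atoms: tert-butyldimethylsilyl chloride (TBSCl), CC(C)(C)[Si](C)(C)Cl
Why: Imidazole-promoted silyl ether formation at the unhindered secondary alcohol should proceed without touching the ketone or either stereocentre.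

Step 2
Reactants: 2 (4R,6R)-4-(tert-butyldimethylsilyloxy)-2,2,6-trimethylcyclohexan-1-one
Product: 3 (4R)-4-(tert-butyldimethylsilyloxy)-2,6,6-trimethylcyclohex-1-en-1-yl trifluoromethanesulfonate
Conditions: LiN(i-Pr)2, THF, −78 °C; then PhNTf2, −78 to 23 °C
Reagents that add atoms: N-phenylbis(trifluoromethanesulfonimide) (PhNTf2), O=S(=O)(N(c1ccccc1)S(=O)(=O)C(F)(F)F)C(F)(F)F
Why: The ketone can enolise only toward the methyl-bearing carbon (the other α-carbon is quaternary), so enolate O-triflation (enol triflate formation) should give a single tetrasubstituted enol triflate, deleting the methyl-bearing stereocentre and leaving the silyloxy carbon R.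

Step 3
Reactants: 3 (4R)-4-(tert-butyldimethylsilyloxy)-2,6,6-trimethylcyclohex-1-en-1-yl trifluoromethanesulfonate, 4 (E)-3-methylpent-2-en-4-yn-1-ol
Product: 5 (2E)-5-[(4R)-4-(tert-butyldimethylsilyloxy)-2,6,6-trimethylcyclohex-1-en-1-yl]-3-methylpent-2-en-4-yn-1-ol
Conditions: Pd(PPh3)4 (5 mol %), CuI (10 mol %), Et3N, DMF, 60 °C
Reagents that add atoms: none
Why: Sonogashira coupling of the alkenyl triflate with the terminal alkyne should form the C6–C7 bond with the E alkene of the enynol carried through unchanged, the free allylic alcohol and the silyl ether being tolerated.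

Step 4
Reactants: 5 (2E)-5-[(4R)-4-(tert-butyldimethylsilyloxy)-2,6,6-trimethylcyclohex-1-en-1-yl]-3-methylpent-2-en-4-yn-1-ol
Product: 6 (2E)-5-[(4R)-4-(tert-butyldimethylsilyloxy)-2,6,6-trimethylcyclohex-1-en-1-yl]-3-methylpent-2-en-4-ynal
Conditions: MnO2 (excess), CH2Cl2, 23 °C
Reagents that add atoms: none
Why: Allylic oxidation with MnO2 is selective for the allylic alcohol and should leave the enyne, the silyl ether and the C9=C10 geometry untouched.

Step 5
Reactants: 6 (2E)-5-[(4R)-4-(tert-butyldimethylsilyloxy)-2,6,6-trimethylcyclohex-1-en-1-yl]-3-methylpent-2-en-4-ynal, 7 diethyl [3-(trimethylsilyl)prop-2-yn-1-yl]phosphonate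
Product: 8 tert-butyl{[(1R)-3,5,5-trimethyl-4-[(3E,5E)-3-methyl-8-(trimethylsilyl)octa-3,5-diene-1,7-diyn-1-yl]cyclohex-3-en-1-yl]oxy}dimethylsilane
Conditions: 7, LiN(SiMe3)2, THF, −78 °C; then 6, −78 to 0 °C
Reagents that add atoms: none
Why: Horner–Wadsworth–Emmons olefination with the lithiated silylpropargyl phosphonate should form C11=C12 with E selectivity under the usual thermodynamic control, the C-silyl group masking the acetylenic hydrogen.

Step 6
Reactants: 8 tert-butyl{[(1R)-3,5,5-trimethyl-4-[(3E,5E)-3-methyl-8-(trimethylsilyl)octa-3,5-diene-1,7-diyn-1-yl]cyclohex-3-en-1-yl]oxy}dimethylsilane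
Product: 9 tert-butyl{[(1R)-3,5,5-trimethyl-4-[(3E,5E)-3-methylocta-3,5-diene-1,7-diyn-1-yl]cyclohex-3-en-1-yl]oxy}dimethylsilane
Conditions: K2CO3 (cat.), MeOH/THF, 23 °C
Reagents that add atoms: none
Why: Carbonate-catalysed methanolysis of the alkynyl C–Si bond (protodesilylation) is much faster than cleavage of the secondary silyl ether, so only the terminal alkyne should be released.

Step 7
Reactants: 3 (4R)-4-(tert-butyldimethylsilyloxy)-2,6,6-trimethylcyclohex-1-en-1-yl trifluoromethanesulfonate, 10 (4-bromobut-1-yn-1-yl)trimethylsilane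
Product: 12 tert-butyldimethyl{[(1R)-3,5,5-trimethyl-4-[4-(trimethylsilyl)but-3-yn-1-yl]cyclohex-3-en-1-yl]oxy}silane, via organozinc bromide 11 (not isolated)
Conditions: 10, Zn dust (activated with 1,2-dibromoethane and Me3SiCl), LiCl, THF, 50 °C; then 3, Pd(OAc)2 (3 mol %), SPhos (6 mol %), THF/NMP, 60 °C
Reagents that add atoms: none
Why: Negishi coupling of the primary alkylzinc bromide (from zinc insertion into the C–Br bond) with the alkenyl triflate should form the C6'–C7' sp2–sp3 bond, the bulky biarylphosphine favouring reductive elimination over β-hydride elimination at the crowded centre.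

Step 8
Reactants: 12 tert-butyldimethyl{[(1R)-3,5,5-trimethyl-4-[4-(trimethylsilyl)but-3-yn-1-yl]cyclohex-3-en-1-yl]oxy}silane
Product: 13 {[(1R)-4-(but-3-yn-1-yl)-3,5,5-trimethylcyclohex-3-en-1-yl]oxy}(tert-butyl)dimethylsilane
Conditions: K2CO3 (cat.), MeOH/THF, 23 °C
Reagents that add atoms: none
Why: The same selective protodesilylation of the alkynylsilane as in step 6 should free the terminal alkyne and keep the silyl ether.

Step 9
Reactants: 14 acetylene
Product: 15 (E)-1-bromo-2-iodoethene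
Conditions: IBr, 48% aq HBr, 0 °C, acetylene passed through
Reagents that add atoms: iodine monobromide (IBr), BrI
Why: Electrophilic anti addition of IBr across the triple bond (halogenation through an iodonium ion) should give the E dihaloethene, whose two halogens differ strongly in reactivity toward palladium.

Step 10
Reactants: 13 {[(1R)-4-(but-3-yn-1-yl)-3,5,5-trimethylcyclohex-3-en-1-yl]oxy}(tert-butyl)dimethylsilane, 16 trimethylaluminium (AlMe3), 15 (E)-1-bromo-2-iodoethene
Product: 18 tert-butyl{[(1R)-4-[(3E,5E)-6-bromo-3-methylhexa-3,5-dien-1-yl]-3,5,5-trimethylcyclohex-3-en-1-yl]oxy}dimethylsilane, via alkenylalane 17 (not isolated)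
Conditions: 16 (2 equiv), Cp2ZrCl2 (0.25 equiv), CH2Cl2, 23 °C; volatiles removed in vacuo; then 15 (1.2 equiv), ZnCl2 (promoter), Pd(PPh3)4 (3 mol %), THF, 0 to 23 °C
Reagents that add atoms: none
Why: Zr-catalysed syn methylalumination of the terminal alkyne (Negishi carboalumination) should place methyl on C9' and aluminium on C10' with E geometry, and the Pd/Zn-catalysed Negishi coupling should then occur with retention only at the more reactive C–I bond, keeping the C–Br bond for the next round.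

Step 11
Reactants: 18 tert-butyl{[(1R)-4-[(3E,5E)-6-bromo-3-methylhexa-3,5-dien-1-yl]-3,5,5-trimethylcyclohex-3-en-1-yl]oxy}dimethylsilane, 19 ethynylmagnesium bromide
Product: 21 tert-butyl{[(1R)-3,5,5-trimethyl-4-[(3E,5E)-3-methylocta-3,5-dien-7-yn-1-yl]cyclohex-3-en-1-yl]oxy}dimethylsilane, via ethynylzinc bromide 20 (not isolated)
Conditions: 19 (1.5 equiv), ZnBr2 (1.5 equiv), THF, 0 °C; then 18, Pd(PPh3)4 (3 mol %), THF, 23 °C
Reagents that add atoms: none
Why: Pd-catalysed Negishi alkynylation of the (E)-alkenyl bromide with ethynylzinc bromide, made in the flask by transmetalation, should install the terminal C13'≡C14' alkyne with retention of both alkene geometries.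

Step 12
Reactants: 21 tert-butyl{[(1R)-3,5,5-trimethyl-4-[(3E,5E)-3-methylocta-3,5-dien-7-yn-1-yl]cyclohex-3-en-1-yl]oxy}dimethylsilane, 16 trimethylaluminium (AlMe3), 15 (E)-1-bromo-2-iodoethene
Product: 23 tert-butyl{[(1R)-4-[(3E,5E,7E,9E)-10-bromo-3,7-dimethyldeca-3,5,7,9-tetraen-1-yl]-3,5,5-trimethylcyclohex-3-en-1-yl]oxy}dimethylsilane, via alkenylalane 22 (not isolated)
Conditions: 16 (2 equiv), Cp2ZrCl2 (0.25 equiv), CH2Cl2, 23 °C; volatiles removed in vacuo; then 15 (1.2 equiv), ZnCl2 (promoter), Pd(PPh3)4 (3 mol %), THF, 0 to 23 °C, dark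
Reagents that add atoms: none
Why: The carboalumination/Negishi sequence of step 10, now on a conjugated dienyne, should set C13'(methyl)=C14' as E by syn addition and couple only at the C–I bond to give the all-E bromotetraene.

Step 13
Reactants: 9 tert-butyl{[(1R)-3,5,5-trimethyl-4-[(3E,5E)-3-methylocta-3,5-diene-1,7-diyn-1-yl]cyclohex-3-en-1-yl]oxy}dimethylsilane, 16 trimethylaluminium (AlMe3), 23 tert-butyl{[(1R)-4-[(3E,5E,7E,9E)-10-bromo-3,7-dimethyldeca-3,5,7,9-tetraen-1-yl]-3,5,5-trimethylcyclohex-3-en-1-yl]oxy}dimethylsilane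
Product: 25 (3R,3'R)-3,3'-bis(tert-butyldimethylsilyloxy)-7,8-didehydro-7',8'-dihydro-β,β-carotene, via alkenylalane 24 (not isolated)
Conditions: 9, 16 (2 equiv), Cp2ZrCl2 (0.5 equiv), CH2Cl2, 23 °C; volatiles removed in vacuo; then 23 (0.9 equiv), ZnCl2 (promoter), Pd2(dba)3 (2.5 mol %), tri(2-furyl)phosphine (10 mol %), THF/DMF, 23 °C, dark
Reagents that add atoms: none
Why: Cp2ZrCl2 and AlMe3 generate a Zr/Al bimetallic methyl species that adds methyl and metal syn across the terminal C13≡C14 bond of 9, methyl (the future C20) to the internal carbon C13 and aluminium to C14, to give the (E)-alkenylalane 24; after removal of excess AlMe3 the alkenyl group is relayed through zinc to the alkenylpalladium bromide formed by stereoretentive oxidative addition of the C15–Br bond of 23 to zerovalent palladium, and reductive elimination forms the C14–C15 bond. The closest known reaction type is the one-pot Zr-catalysed methylalumination/Pd- and Zn-catalysed alkenyl–alkenyl Negishi coupling of conjugated enynes with alkenyl halides used for polyene assembly. No ring is closed in this step. No stereocentre is created; the new stereo element is the C13=C14 double bond, whose E geometry is dictated by the syn mode of carbometalation, while C15=C15' keeps the E geometry of the bromide and C3 and C3' are remote and untouched. The step needs chemoselectivity for the terminal alkyne over the internal C7≡C8 alkyne and regioselectivity for methyl at C13: terminal alkynes are carbometalated far faster than internal ones, the C7≡C8 bond is screened by the C1 gem-dimethyl group and the C5 and C9 methyl groups, and the metal goes to the unhindered terminal carbon. Both hydroxyls are masked as silyl ethers so that no acidic hydrogen quenches the alane.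

Step 14
Reactants: 25 (3R,3'R)-3,3'-bis(tert-butyldimethylsilyloxy)-7,8-didehydro-7',8'-dihydro-β,β-carotene
Product: 26 (3R,3'R)-7,8-didehydro-7',8'-dihydro-β,β-carotene-3,3'-diol (all-E)
Conditions: TBAF (4 equiv), THF, 0 to 23 °C, dark; aqueous work-up
Reagents that add atoms: none
Why: Fluoride-mediated desilylation of the two secondary silyl ethers is mild enough that the polyene geometry, the C7≡C8 alkyne and the R configurations at C3 and C3' should be retained, giving the target diol.

**Compound list**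

1 | (4R,6R)-4-hydroxy-2,2,6-trimethylcyclohexan-1-one ((4R,6R)-actinol) | O=C1C(C)(C)C[C@H](O)C[C@H]1C | starting material
2 | (4R,6R)-4-(tert-butyldimethylsilyloxy)-2,2,6-trimethylcyclohexan-1-one | O=C1C(C)(C)C[C@H](O[Si](C)(C)C(C)(C)C)C[C@H]1C | intermediate
3 | (4R)-4-(tert-butyldimethylsilyloxy)-2,6,6-trimethylcyclohex-1-en-1-yl trifluoromethanesulfonate | CC1=C(OS(=O)(=O)C(F)(F)F)C(C)(C)C[C@H](O[Si](C)(C)C(C)(C)C)C1 | intermediate
4 | (E)-3-methylpent-2-en-4-yn-1-ol | C#C/C(C)=C/CO | starting material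
5 | (2E)-5-[(4R)-4-(tert-butyldimethylsilyloxy)-2,6,6-trimethylcyclohex-1-en-1-yl]-3-methylpent-2-en-4-yn-1-ol | CC1=C(C#C/C(C)=C/CO)C(C)(C)C[C@H](O[Si](C)(C)C(C)(C)C)C1 | intermediate
6 | (2E)-5-[(4R)-4-(tert-butyldimethylsilyloxy)-2,6,6-trimethylcyclohex-1-en-1-yl]-3-methylpent-2-en-4-ynal | CC1=C(C#C/C(C)=C/C=O)C(C)(C)C[C@H](O[Si](C)(C)C(C)(C)C)C1 | intermediate
7 | diethyl [3-(trimethylsilyl)prop-2-yn-1-yl]phosphonate | CCOP(=O)(CC#C[Si](C)(C)C)OCC | starting material
8 | tert-butyl{[(1R)-3,5,5-trimethyl-4-[(3E,5E)-3-methyl-8-(trimethylsilyl)octa-3,5-diene-1,7-diyn-1-yl]cyclohex-3-en-1-yl]oxy}dimethylsilane | CC1=C(C#C/C(C)=C/C=C/C#C[Si](C)(C)C)C(C)(C)C[C@H](O[Si](C)(C)C(C)(C)C)C1 | intermediate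
9 | tert-butyl{[(1R)-3,5,5-trimethyl-4-[(3E,5E)-3-methylocta-3,5-diene-1,7-diyn-1-yl]cyclohex-3-en-1-yl]oxy}dimethylsilane | CC1=C(C#C/C(C)=C/C=C/C#C)C(C)(C)C[C@H](O[Si](C)(C)C(C)(C)C)C1 | intermediate
10 | (4-bromobut-1-yn-1-yl)trimethylsilane | C[Si](C)(C)C#CCCBr | starting material
11 | [4-(trimethylsilyl)but-3-yn-1-yl]zinc bromide | C[Si](C)(C)C#CCC[Zn]Br | intermediate
12 | tert-butyldimethyl{[(1R)-3,5,5-trimethyl-4-[4-(trimethylsilyl)but-3-yn-1-yl]cyclohex-3-en-1-yl]oxy}silane | CC1=C(CCC#C[Si](C)(C)C)C(C)(C)C[C@H](O[Si](C)(C)C(C)(C)C)C1 | intermediate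
13 | {[(1R)-4-(but-3-yn-1-yl)-3,5,5-trimethylcyclohex-3-en-1-yl]oxy}(tert-butyl)dimethylsilane | CC1=C(CCC#C)C(C)(C)C[C@H](O[Si](C)(C)C(C)(C)C)C1 | intermediate
14 | acetylene | C#C | starting material
15 | (E)-1-bromo-2-iodoethene | Br/C=C/I | intermediate
16 | trimethylaluminium (AlMe3) | C[Al](C)C | starting material
17 | {(1E)-4-[(4R)-4-(tert-butyldimethylsilyloxy)-2,6,6-trimethylcyclohex-1-en-1-yl]-2-methylbut-1-en-1-yl}dimethylalane | CC1=C(CC/C(C)=C/[Al](C)C)C(C)(C)C[C@H](O[Si](C)(C)C(C)(C)C)C1 | intermediate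
18 | tert-butyl{[(1R)-4-[(3E,5E)-6-bromo-3-methylhexa-3,5-dien-1-yl]-3,5,5-trimethylcyclohex-3-en-1-yl]oxy}dimethylsilane | CC1=C(CC/C(C)=C/C=C/Br)C(C)(C)C[C@H](O[Si](C)(C)C(C)(C)C)C1 | intermediate
19 | ethynylmagnesium bromide | C#C[Mg]Br | starting material
20 | ethynylzinc bromide | C#C[Zn]Br | intermediate
21 | tert-butyl{[(1R)-3,5,5-trimethyl-4-[(3E,5E)-3-methylocta-3,5-dien-7-yn-1-yl]cyclohex-3-en-1-yl]oxy}dimethylsilane | CC1=C(CC/C(C)=C/C=C/C#C)C(C)(C)C[C@H](O[Si](C)(C)C(C)(C)C)C1 | intermediate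
22 | {(1E,3E,5E)-8-[(4R)-4-(tert-butyldimethylsilyloxy)-2,6,6-trimethylcyclohex-1-en-1-yl]-2,6-dimethylocta-1,3,5-trien-1-yl}dimethylalane | CC1=C(CC/C(C)=C/C=C/C(C)=C/[Al](C)C)C(C)(C)C[C@H](O[Si](C)(C)C(C)(C)C)C1 | intermediate
23 | tert-butyl{[(1R)-4-[(3E,5E,7E,9E)-10-bromo-3,7-dimethyldeca-3,5,7,9-tetraen-1-yl]-3,5,5-trimethylcyclohex-3-en-1-yl]oxy}dimethylsilane | CC1=C(CC/C(C)=C/C=C/C(C)=C/C=C/Br)C(C)(C)C[C@H](O[Si](C)(C)C(C)(C)C)C1 | intermediate
24 | {(1E,3E,5E)-8-[(4R)-4-(tert-butyldimethylsilyloxy)-2,6,6-trimethylcyclohex-1-en-1-yl]-2,6-dimethylocta-1,3,5-trien-7-yn-1-yl}dimethylalane | CC1=C(C#C/C(C)=C/C=C/C(C)=C/[Al](C)C)C(C)(C)C[C@H](O[Si](C)(C)C(C)(C)C)C1 | intermediate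
25 | (3R,3'R)-3,3'-bis(tert-butyldimethylsilyloxy)-7,8-didehydro-7',8'-dihydro-β,β-carotene | CC1=C(C#C/C(C)=C/C=C/C(C)=C/C=C/C=C(C)/C=C/C=C(\C)CCC2=C(C)C[C@@H](O[Si](C)(C)C(C)(C)C)CC2(C)C)C(C)(C)C[C@H](O[Si](C)(C)C(C)(C)C)C1 | intermediate
26 | (3R,3'R)-7,8-didehydro-7',8'-dihydro-β,β-carotene-3,3'-diol (CNP0178054.1) | CC1=C(C#C/C(C)=C/C=C/C(C)=C/C=C/C=C(C)/C=C/C=C(\C)CCC2=C(C)C[C@@H](O)CC2(C)C)C(C)(C)C[C@H](O)C1 | target

**Step count**

Total steps: 14. Longest linear sequence: 9 steps (steps 1, 2, 7, 8, 10, 11, 12, 13, 14).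

**Steps most likely to fail**

1. Step 13 (key step). What may go wrong: protonolysis of the alkenyl–aluminium bond or transfer of a methyl group in place of the alkenyl group during the one-pot relay from aluminium through zinc to palladium, and carbometalation drifting to the internal C7≡C8 alkyne on long exposure. The fallback sets out from 9 and 23 and comes back at 25. Alane 24 is generated with a short reaction time and quenched with I2 (THF, −30 °C) to give the isolable ring A (E)-alkenyl iodide F1. Bromide 23 is converted by Miyaura borylation (B2pin2, PdCl2(dppf), KOPh, toluene, 50 °C) into the ring B tetraenyl pinacol boronate F2. Suzuki–Miyaura coupling of F1 with F2 (Pd(PPh3)4, aq KOH, THF, 23 °C) should then give 25, so the union no longer depends on an aluminium or zinc species surviving next to the sensitive bromide.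

2. Step 7. What may go wrong: slow transfer of the primary alkyl group from zinc to the crowded alkenylpalladium centre, so that β-hydride elimination and reduction of the triflate take over. The fallback sets out from 3 and comes back at 12. Pd-catalysed methoxycarbonylation of 3 (Pd(OAc)2, dppp, CO, MeOH, Et3N, DMF, 70 °C) gives the ring B methyl ester F3. Reduction with i-Bu2AlH (CH2Cl2, −78 °C) gives the allylic alcohol F4, and CBr4/PPh3 (CH2Cl2, 0 °C) gives the allylic bromide F5. SN2 alkylation of 3-lithio-1-(trimethylsilyl)propyne F6 (made from 1-(trimethylsilyl)propyne and n-BuLi, THF, −78 °C) with F5 forms the C7'–C8' bond and gives 12.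

3. Step 12. What may go wrong: coupling at both halogens of 15, which would give a symmetrical dimer, and E/Z isomerisation or decomposition of the light-sensitive bromotetraene during isolation. The fallback sets out from 21 and comes back at 25. Alane 22 is generated as in step 12 and quenched with I2 to give the trienyl iodide F7. Stille coupling of F7 with an excess of commercial (E)-1,2-bis(tributylstannyl)ethene (PdCl2(MeCN)2, DMF, 23 °C) gives the tetraenylstannane F8, which can be purified and stored. Iododestannylation (I2, CH2Cl2, 0 °C) converts F8 just before use into the tetraenyl iodide F9, which takes the place of 23 in step 13 and gives 25.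

Further compounds
F1 | step 13 | tert-butyl{[(1R)-4-[(3E,5E,7E)-8-iodo-3,7-dimethylocta-3,5,7-trien-1-yn-1-yl]-3,5,5-trimethylcyclohex-3-en-1-yl]oxy}dimethylsilane | CC1=C(C#C/C(C)=C/C=C/C(C)=C/I)C(C)(C)C[C@H](O[Si](C)(C)C(C)(C)C)C1
F2 | step 13 | tert-butyl{[(1R)-4-[(3E,5E,7E,9E)-3,7-dimethyl-10-(4,4,5,5-tetramethyl-1,3,2-dioxaborolan-2-yl)deca-3,5,7,9-tetraen-1-yl]-3,5,5-trimethylcyclohex-3-en-1-yl]oxy}dimethylsilane | CC1=C(CC/C(C)=C/C=C/C(C)=C/C=C/B2OC(C)(C)C(C)(C)O2)C(C)(C)C[C@H](O[Si](C)(C)C(C)(C)C)C1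
F3 | step 7 | methyl (4R)-4-(tert-butyldimethylsilyloxy)-2,6,6-trimethylcyclohex-1-ene-1-carboxylate | CC1=C(C(=O)OC)C(C)(C)C[C@H](O[Si](C)(C)C(C)(C)C)C1
F4 | step 7 | [(4R)-4-(tert-butyldimethylsilyloxy)-2,6,6-trimethylcyclohex-1-en-1-yl]methanol | CC1=C(CO)C(C)(C)C[C@H](O[Si](C)(C)C(C)(C)C)C1
F5 | step 7 | {[(1R)-4-(bromomethyl)-3,5,5-trimethylcyclohex-3-en-1-yl]oxy}(tert-butyl)dimethylsilane | CC1=C(CBr)C(C)(C)C[C@H](O[Si](C)(C)C(C)(C)C)C1
F6 | step 7 | 3-lithio-1-(trimethylsilyl)propyne | [Li]CC#C[Si](C)(C)C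
F7 | step 12 | tert-butyl{[(1R)-4-[(3E,5E,7E)-8-iodo-3,7-dimethylocta-3,5,7-trien-1-yl]-3,5,5-trimethylcyclohex-3-en-1-yl]oxy}dimethylsilane | CC1=C(CC/C(C)=C/C=C/C(C)=C/I)C(C)(C)C[C@H](O[Si](C)(C)C(C)(C)C)C1
F8 | step 12 | tert-butyl{[(1R)-4-[(3E,5E,7E,9E)-3,7-dimethyl-10-(tributylstannyl)deca-3,5,7,9-tetraen-1-yl]-3,5,5-trimethylcyclohex-3-en-1-yl]oxy}dimethylsilane | CC1=C(CC/C(C)=C/C=C/C(C)=C/C=C/[Sn](CCCC)(CCCC)CCCC)C(C)(C)C[C@H](O[Si](C)(C)C(C)(C)C)C1
F9 | step 12 | tert-butyl{[(1R)-4-[(3E,5E,7E,9E)-10-iodo-3,7-dimethyldeca-3,5,7,9-tetraen-1-yl]-3,5,5-trimethylcyclohex-3-en-1-yl]oxy}dimethylsilane | CC1=C(CC/C(C)=C/C=C/C(C)=C/C=C/I)C(C)(C)C[C@H](O[Si](C)(C)C(C)(C)C)C1
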